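**Plan**

- Retrosynthesis: the two benzyl O–C bonds on the catechol oxygens are cut first (protecting groups). Both bonds at the ester carbonyl, C1(aryl)–C(=O) and C(=O)–O(chain), are then cut together, leaving a 3-bromocatechol dibenzyl ether, carbon monoxide and 16-methylheptadecan-1-ol. The alcohol is cut at C12–C13 into a C12 bromo alcohol and a 4-methylpentyl Grignard reagent.
- Enabling feature: the ester carbonyl is a single carbon held between ring carbon C1 of the benzene ring (next to the C2 oxygen) and the oxygen of the iso-C18 chain. It can therefore be delivered as CO between an aryl C–Br bond and an alcohol O–H bond.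
- Forward order: no ring is made; the benzene ring is bought with its 1,2,3-pattern in place. The catechol is benzylated, the chain is assembled (C12 + C6), then arene, CO and alcohol are joined in one operation, and the benzyl ethers are removed last.
- Stereochemistry: the target has no stereocentre and no double-bond geometry, so nothing has to be set.

Key step: step 5

Assumption: the tetrahydropyranyl ethers of the chain synthesis are racemic at the acetal carbon; this centre is temporary and is removed before the key step.

**Route**

Step 1
Reactants: 1 3-bromocatechol (3-bromobenzene-1,2-diol); 2 benzyl bromide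
Product: 3 1-bromo-2,3-bis(benzyloxy)benzene
Conditions: 2 (2.3 equiv), K2CO3 (3 equiv), DMF, 60 °C, under N2
Reagents that add atoms: none
Why: Williamson ether synthesis, in which both phenoxides formed by K2CO3 displace bromide from the benzylic halide by SN2 while the aryl C–Br bond is inert.

Step 2
Reactants: 4 12-bromododecan-1-ol; 5 3,4-dihydro-2H-pyran
Product: 6 2-[(12-bromododecyl)oxy]oxane (racemic tetrahydropyranyl ether)
Conditions: 5 (1.5 equiv), PPTS (5 mol%), CH2Cl2, rt
Reagents that add atoms: none
Why: Acid-catalysed tetrahydropyranylation (addition of the alcohol to the oxocarbenium ion from the enol ether) masks the O–H before the Grignard step; the new acetal carbon forms as a racemate without control, which does not matter because it is removed in step 4.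

Step 3
Reactants: 7 1-bromo-4-methylpentane; 6 2-[(12-bromododecyl)oxy]oxane
Product: 9 2-[(16-methylheptadecyl)oxy]oxane, via (4-methylpentyl)magnesium bromide 8 (not isolated)
Conditions: 7 (1.5 equiv), Mg, THF, 45 °C; then 6, Li2CuCl4 (3 mol%), THF, −10 °C to rt
Reagents that add atoms: none
Why: Kochi-type copper-catalysed sp3–sp3 cross-coupling, in which Grignard reagent 8 reduces Li2CuCl4 to a monovalent copper species and forms a cuprate that displaces the unhindered primary bromide of 6, while the acetal is inert to the organometallics.

Step 4
Reactants: 9 2-[(16-methylheptadecyl)oxy]oxane
Product: 10 16-methylheptadecan-1-ol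
Conditions: TsOH·H2O (10 mol%), MeOH/THF, rt
Reagents that add atoms: none
Why: Acid-catalysed transacetalisation, in which methanol traps the oxocarbenium ion and releases the primary alcohol; the saturated chain has nothing else that can react.

Step 5
Reactants: 3 1-bromo-2,3-bis(benzyloxy)benzene (1.2 equiv); 10 16-methylheptadecan-1-ol; 11 carbon monoxide
Product: 12 16-methylheptadecyl 2,3-bis(benzyloxy)benzoate
Conditions: CO (1 atm, balloon), Pd(OAc)2 (3 mol%), Xantphos (4 mol%), Et3N (3 equiv), toluene, 90 °C
Reagents that add atoms: none
Why: Pd(OAc)2 is reduced in the flask to zerovalent palladium, which adds oxidatively into the C1–Br bond of 3; CO then coordinates and migrates into the aryl–palladium bond to give an aroyl complex of divalent palladium, and alcohol 10 with Et3N cleaves that complex to release ester 12, return zerovalent palladium and leave the HBr as triethylammonium bromide. The closest known reaction type is the Heck-type alkoxycarbonylation of aryl bromides with primary alcohols at atmospheric CO pressure under Pd(OAc)2/Xantphos catalysis. No ring closes and no stereocentre forms, so there is no closure mode or stereocontrol to assign; the two new bonds are C1(aryl)–C(=O) and C(=O)–O. The step needs chemoselectivity for CO insertion over direct C–O coupling to an aryl alkyl ether and over hydrodebromination; the CO atmosphere makes insertion into the aryl–palladium bond faster than alkoxide attack, and the wide bite angle of Xantphos keeps the catalyst active at 1 atm CO despite the ortho benzyloxy group. The bromine at C1 fixes the site, and because both phenols are benzylated, alcohol 10 is the only nucleophile present.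

Step 6
Reactants: 12 16-methylheptadecyl 2,3-bis(benzyloxy)benzoate
Product: 13 Gentiside D (16-methylheptadecyl 2,3-dihydroxybenzoate)
Conditions: H2 (1 atm), Pd/C (10 wt% Pd), EtOAc, rt
Reagents that add atoms: none
Why: Catalytic hydrogenolysis cleaves the two benzylic C–O bonds to toluene and the free catechol, while the saturated alkyl benzoate has no bond that hydrogen cleaves under these conditions.

**Compound list**

1 | 3-bromocatechol (3-bromobenzene-1,2-diol) | Oc1cccc(Br)c1O | starting material
2 | benzyl bromide | BrCc1ccccc1 | starting material
3 | 1-bromo-2,3-bis(benzyloxy)benzene | Brc1cccc(OCc2ccccc2)c1OCc1ccccc1 | intermediate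
4 | 12-bromododecan-1-ol | OCCCCCCCCCCCCBr | starting material
5 | 3,4-dihydro-2H-pyran | C1=COCCC1 | starting material
6 | 2-[(12-bromododecyl)oxy]oxane (racemic) | BrCCCCCCCCCCCCOC1CCCCO1 | intermediate
7 | 1-bromo-4-methylpentane | CC(C)CCCBr | starting material
8 | (4-methylpentyl)magnesium bromide | CC(C)CCC[Mg]Br | intermediate (not isolated)
9 | 2-[(16-methylheptadecyl)oxy]oxane (racemic) | CC(C)CCCCCCCCCCCCCCCOC1CCCCO1 | intermediate
10 | 16-methylheptadecan-1-ol | CC(C)CCCCCCCCCCCCCCCO | intermediate
11 | carbon monoxide | [C-]#[O+] | starting material
12 | 16-methylheptadecyl 2,3-bis(benzyloxy)benzoate | CC(C)CCCCCCCCCCCCCCCOC(=O)c1cccc(OCc2ccccc2)c1OCc1ccccc1 | intermediate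
13 | Gentiside D (16-methylheptadecyl 2,3-dihydroxybenzoate) | CC(C)CCCCCCCCCCCCCCCOC(=O)c1cccc(O)c1O | target

**Count**

Total steps: 6. Longest linear sequence: 5 steps (steps 2, 3, 4, 5 and 6, from 12-bromododecan-1-ol); step 1 is a one-step side branch that joins at step 5.

**Steps most likely to fail**

Step 5. With only about one equivalent of a long-chain alcohol, alcoholysis of the aroyl-palladium intermediate may be slow. Hydrodebromination, or loss of the catalyst to inactive palladium carbonyl species and palladium black, could then overtake ester formation. Oxidative addition at the electron-rich, ortho-substituted bromide may also be sluggish. Fallback: setting out from 3, bromine–lithium exchange with n-BuLi in THF at −78 °C followed by a CO2 quench and acidic work-up should give 2,3-bis(benzyloxy)benzoic acid F1. Steglich esterification of this acid with alcohol 10 (EDC·HCl, DMAP, CH2Cl2, rt) then comes back to the route at 12. The carbonyl carbon still enters as a one-carbon unit at the former C–Br site.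

Step 3. Wurtz-type homocoupling during Grignard formation, reduction or elimination of the alkyl bromide at copper, or incomplete conversion could leave a mixture of long-chain ethers that is hard to separate. Fallback: setting out from 6, heating with PPh3 in MeCN (NaHCO3 buffer, reflux) should give [12-(oxan-2-yloxy)dodecyl]triphenylphosphonium bromide F2. Deprotonation with NaN(SiMe3)2 in THF at −78 °C and Wittig reaction with commercial 4-methylpentanal should give 2-{[(12Z)-16-methylheptadec-12-en-1-yl]oxy}oxane F3, whose geometry is of no consequence. Hydrogenation of the alkene (H2, Pd/C, EtOAc with a trace of Et3N to protect the acetal) then comes back to the route at 9.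

Step 6. Hydrogenolysis may stall after loss of the first benzyl group, the Pd/C may be poisoned by phosphine carried over from step 5, and the free catechol may oxidise in air during handling. Fallback: setting out from 12, Lewis-acid debenzylation with BCl3 and pentamethylbenzene as benzyl-cation scavenger (CH2Cl2, −78 °C, then MeOH quench) cleaves aryl benzyl ethers without hydrogen and tolerates the alkyl ester. It comes back to the route directly at 13, and no new compound is made on this path (F0).

**Further compounds**

F1 | step 5 | 2,3-bis(benzyloxy)benzoic acid | O=C(O)c1cccc(OCc2ccccc2)c1OCc1ccccc1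
F2 | step 3 | [12-(oxan-2-yloxy)dodecyl]triphenylphosphonium bromide | [Br-].c1ccccc1[P+](c1ccccc1)(c1ccccc1)CCCCCCCCCCCCOC1CCCCO1
F3 | step 3 | 2-{[(12Z)-16-methylheptadec-12-en-1-yl]oxy}oxane | CC(C)CC/C=C\CCCCCCCCCCCOC1CCCCO1
F0 | step 6 | none | none
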